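Both quinone rings are disconnected, through their hydroquinone dimethyl ethers, to a four-membered ring. Heating a 4-alkenyl-4-methoxycyclobut-2-enone that carries CH2CO2Me on its β-carbon should open the ring (4π) to a dienylketene, which closes (6π) and tautomerises to the fully substituted phenol in one operation. The step exploits the para-dioxygenated six-membered ring (numbered as 3,6-dioxocyclohexa-1,4-dien-1-yl): carbonyl carbon C-6, flanked by the ester-bearing C-1 and the geranyl-bearing C-5, is the former sp3 ring carbon, C-3 is the cyclobutenone carbonyl carbon, and C-5/C-4 come from the 1-geranylvinyl group. Oxidative enolate dimerisation of the resulting arylacetate then builds the meso succinate, and oxidative demethylation unveils both quinones last.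

Key step: step 6

Remark on the chemistry: the two stereocentres of the target carry opposite descriptors in a constitutionally symmetric molecule, so the target is the meso (2R,3S) succinate. The cyclobutenone intermediates with one quaternary centre are racemic; that centre is erased in step 6.

Step 1
Reactants: 1 geranyl bromide; 2 ethynylmagnesium bromide
Product: 3 (4E)-5,9-dimethyldeca-4,8-dien-1-yne
Conditions: 2 (3 equiv), CuCl (5 mol%), THF, 0 °C to 40 °C
Reagents that add atoms: none
Why: Copper-catalysed SN2 coupling of an alkynyl Grignard reagent with a primary allylic bromide (skipped-enyne synthesis) should occur at the unhindered CH2 terminus with retention of the E alkene, the excess of 2 suppressing double allylation.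

Step 2
Reactants: 3 (4E)-5,9-dimethyldeca-4,8-dien-1-yne
Product: 5 (4E)-2-bromo-5,9-dimethyldeca-1,4,8-triene, via bromoboration adduct 4 (not isolated)
Conditions: B-bromo-9-borabicyclo[3.3.1]nonane (1.0 equiv), CH2Cl2, 0 °C; then AcOH, 0 °C to rt
Reagents that add atoms: B-bromo-9-borabicyclo[3.3.1]nonane BrB1C2CCCC1CCC2
Why: Markovnikov syn-bromoboration of the terminal alkyne (haloboration) followed by protonolysis of the vinyl C–B bond should give the 2-bromo-1-alkene, the trisubstituted alkenes being inert to the B–Br reagent at 0 °C.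

Step 3
Reactants: 6 diisopropyl squarate
Product: 8 3-(propan-2-yloxy)cyclobut-3-ene-1,2-dione, via hydroxycyclobutenone 7 (not isolated)
Conditions: LiAlH(OtBu)3, THF, 0 °C; then conc. HCl, CH2Cl2, rt
Reagents that add atoms: water O
Why: Hydride adds 1,2 to one of the two equivalent squarate carbonyls, and acid then ionises the allylic carbinol and hydrolyses the resulting oxocarbenium ion (1,3-carbonyl transposition with loss of propan-2-ol) to the semisquarate.

Step 4
Reactants: 5 (4E)-2-bromo-5,9-dimethyldeca-1,4,8-triene; 8 3-(propan-2-yloxy)cyclobut-3-ene-1,2-dione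
Product: 11 4-[(4E)-5,9-dimethyldeca-1,4,8-trien-2-yl]-4-methoxy-3-(propan-2-yloxy)cyclobut-2-en-1-one, via vinyllithium 9 (not isolated), via lithium alkoxide 10 (not isolated)
Conditions: 5, tert-butyllithium (2.1 equiv), Et2O, −78 °C; add to 8, THF, −78 °C; then MeOTf, −78 °C to 0 °C
Reagents that add atoms: methyl trifluoromethanesulfonate COS(=O)(=O)C(F)(F)F
Why: Bromine–lithium exchange gives the vinyllithium, which should add 1,2 to the ketone carbonyl next to the C–OiPr carbon (the other carbonyl is deactivated as a vinylogous ester), and the tertiary alkoxide is capped in situ by O-methylation; the new quaternary centre forms as a racemate and is destroyed in step 6.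

Step 5
Reactants: 11 4-[(4E)-5,9-dimethyldeca-1,4,8-trien-2-yl]-4-methoxy-3-(propan-2-yloxy)cyclobut-2-en-1-one; 12 methyl acetate
Product: 15 methyl 2-{4-[(4E)-5,9-dimethyldeca-1,4,8-trien-2-yl]-4-methoxy-3-oxocyclobut-1-en-1-yl}acetate, via lithium enolate 13 (not isolated), via hydroxy ester adduct 14 (not isolated)
Conditions: 12, LiN(iPr)2, THF, −78 °C; then 11, −78 °C; then 1 M HCl, THF, 0 °C to rt
Reagents that add atoms: water O
Why: Stork–Danheiser transposition: the ester enolate adds 1,2 to the vinylogous ester carbonyl and acid-mediated ionisation and enol ether hydrolysis move the carbonyl, leaving CH2CO2Me on the β-carbon; conjugate addition–elimination at the C–OiPr carbon would give the same racemic product.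

Step 6
Reactants: 15 methyl 2-{4-[(4E)-5,9-dimethyldeca-1,4,8-trien-2-yl]-4-methoxy-3-oxocyclobut-1-en-1-yl}acetate
Product: 18 methyl 2-{3-[(2E)-3,7-dimethylocta-2,6-dien-1-yl]-5-hydroxy-2-methoxyphenyl}acetate, via dienylketene 16 (not isolated), via cyclohexadienone 17 (not isolated)
Conditions: toluene (0.02 M), 110 °C, argon
Reagents that add atoms: none
Why: Release of cyclobutenone strain drives a thermal conrotatory 4π-electrocyclic opening of the C(=O)–C(OMe) bond to dienylketene 16, whose ketene carbon then bonds to the terminal CH2 of the 1-geranylvinyl group to give cyclohexa-2,4-dienone 17, and tautomerisation to the phenol makes the sequence irreversible. The closest known reaction type is the thermal ring expansion of 4-alkenyl-4-alkoxycyclobutenones to hydroquinone monoethers (Moore-type rearrangement, also the closing stage of the Danheiser benzannulation). The six-membered ring is closed by a thermal disrotatory 6π-electrocyclisation. No stereocentre is formed and the racemic quaternary centre is erased. The step needs inward rotation of the alkenyl group during ring opening, which the donor methoxy group on the same carbon secures by its preference for outward rotation. The substitution pattern of the arene is fixed by the connectivity of 15, and high dilution disfavours intermolecular trapping of the ketene by the phenol product.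

Step 7
Reactants: 18 methyl 2-{3-[(2E)-3,7-dimethylocta-2,6-dien-1-yl]-5-hydroxy-2-methoxyphenyl}acetate
Product: 19 methyl 2-{3-[(2E)-3,7-dimethylocta-2,6-dien-1-yl]-2,5-dimethoxyphenyl}acetate
Conditions: MeI, K2CO3, acetone, 56 °C
Reagents that add atoms: iodomethane CI
Why: Williamson etherification of the phenoxide, the carbonate being too weak a base to enolise the arylacetate.

Step 8
Reactants: 19 methyl 2-{3-[(2E)-3,7-dimethylocta-2,6-dien-1-yl]-2,5-dimethoxyphenyl}acetate (two molecules)
Product: 23 dimethyl (2R,3S)-2,3-bis{3-[(2E)-3,7-dimethylocta-2,6-dien-1-yl]-2,5-dimethoxyphenyl}butanedioate (meso), via lithium enolate 20 (not isolated), via iodo ester 21 (not isolated), via diastereomer mixture 22 (not isolated)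
Conditions: LiN(iPr)2 (1.05 equiv), THF, −78 °C; I2 (0.5 equiv), −78 °C to rt; then NaOMe, MeOH, 50 °C; crystallisation
Reagents that add atoms: none
Why: Oxidative enolate homocoupling (iodine converts half of enolate 20 into iodo ester 21, which the remaining enolate displaces) gives 22 without facial control, and reversible NaOMe epimerisation of the two benzylic α-ester centres should then enrich the meso isomer, whose centrosymmetric anti conformer avoids an aryl/aryl gauche contact and which is removed by crystallisation.

Step 9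
Reactants: 23 dimethyl (2R,3S)-2,3-bis{3-[(2E)-3,7-dimethylocta-2,6-dien-1-yl]-2,5-dimethoxyphenyl}butanedioate (meso)
Product: 24 dimethyl (2R,3S)-2,3-bis{5-[(2E)-3,7-dimethylocta-2,6-dien-1-yl]-3,6-dioxocyclohexa-1,4-dien-1-yl}butanedioate (target CNP0183145.1)
Conditions: (NH4)2Ce(NO3)6 (5 equiv), MeCN/H2O, 0 °C
Reagents that add atoms: water O
Why: Oxidative demethylation of each hydroquinone dimethyl ether by tetravalent cerium should give the para-quinones with loss of methanol, the cold acidic medium leaving the base-labile benzylic stereocentres and the E-geranyl chains untouched.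

Compound list
1 | geranyl bromide, (2E)-1-bromo-3,7-dimethylocta-2,6-diene | BrC/C=C(\C)CCC=C(C)C | starting material
2 | ethynylmagnesium bromide | C#C[Mg]Br | starting material
3 | (4E)-5,9-dimethyldeca-4,8-dien-1-yne | C#CC/C=C(\C)CCC=C(C)C | intermediate
4 | B-[(1Z,4E)-2-bromo-5,9-dimethyldeca-1,4,8-trien-1-yl]-9-borabicyclo[3.3.1]nonane | Br/C(C/C=C(\C)CCC=C(C)C)=C\B1C2CCCC1CCC2 | intermediate
5 | (4E)-2-bromo-5,9-dimethyldeca-1,4,8-triene | C=C(Br)C/C=C(\C)CCC=C(C)C | intermediate
6 | diisopropyl squarate, 3,4-di(propan-2-yloxy)cyclobut-3-ene-1,2-dione | CC(C)OC1=C(OC(C)C)C(=O)C1=O | starting material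
7 | 4-hydroxy-2,3-di(propan-2-yloxy)cyclobut-2-en-1-one (racemic) | CC(C)OC1=C(OC(C)C)C(O)C1=O | intermediate
8 | 3-(propan-2-yloxy)cyclobut-3-ene-1,2-dione | CC(C)OC1=CC(=O)C1=O | intermediate
9 | [(4E)-5,9-dimethyldeca-1,4,8-trien-2-yl]lithium | [Li]C(=C)C/C=C(\C)CCC=C(C)C | intermediate
10 | lithium 1-[(4E)-5,9-dimethyldeca-1,4,8-trien-2-yl]-4-oxo-2-(propan-2-yloxy)cyclobut-2-en-1-olate (racemic) | [Li]OC1(C(=C)C/C=C(\C)CCC=C(C)C)C(OC(C)C)=CC1=O | intermediate
11 | 4-[(4E)-5,9-dimethyldeca-1,4,8-trien-2-yl]-4-methoxy-3-(propan-2-yloxy)cyclobut-2-en-1-one (racemic) | COC1(C(=C)C/C=C(\C)CCC=C(C)C)C(OC(C)C)=CC1=O | intermediate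
12 | methyl acetate | CC(=O)OC | starting material
13 | lithium enolate of methyl acetate | [Li]OC(=C)OC | intermediate
14 | methyl 2-{1-hydroxy-4-methoxy-3-(propan-2-yloxy)-4-[(4E)-5,9-dimethyldeca-1,4,8-trien-2-yl]cyclobut-2-en-1-yl}acetate (racemic diastereomers) | COC(=O)CC1(O)C=C(OC(C)C)C1(OC)C(=C)C/C=C(\C)CCC=C(C)C | intermediate
15 | methyl 2-{4-[(4E)-5,9-dimethyldeca-1,4,8-trien-2-yl]-4-methoxy-3-oxocyclobut-1-en-1-yl}acetate (racemic) | COC(=O)CC1=CC(=O)C1(OC)C(=C)C/C=C(\C)CCC=C(C)C | intermediate
16 | methyl (3E,7E)-4-methoxy-8,12-dimethyl-5-methylidene-3-(2-oxoethenyl)trideca-3,7,11-trienoate (dienylketene) | O=C=C/C(CC(=O)OC)=C(OC)\C(=C)C/C=C(\C)CCC=C(C)C | intermediate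
17 | methyl 2-{5-[(2E)-3,7-dimethylocta-2,6-dien-1-yl]-6-methoxy-3-oxocyclohexa-1,5-dien-1-yl}acetate | COC(=O)CC1=CC(=O)CC(C/C=C(\C)CCC=C(C)C)=C1OC | intermediate
18 | methyl 2-{3-[(2E)-3,7-dimethylocta-2,6-dien-1-yl]-5-hydroxy-2-methoxyphenyl}acetate | COC(=O)Cc1cc(O)cc(C/C=C(\C)CCC=C(C)C)c1OC | intermediate
19 | methyl 2-{3-[(2E)-3,7-dimethylocta-2,6-dien-1-yl]-2,5-dimethoxyphenyl}acetate | COC(=O)Cc1cc(OC)cc(C/C=C(\C)CCC=C(C)C)c1OC | intermediate
20 | lithium enolate of 19 | [Li]OC(OC)=Cc1cc(OC)cc(C/C=C(\C)CCC=C(C)C)c1OC | intermediate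
21 | methyl 2-iodo-2-{3-[(2E)-3,7-dimethylocta-2,6-dien-1-yl]-2,5-dimethoxyphenyl}acetate (racemic) | COC(=O)C(I)c1cc(OC)cc(C/C=C(\C)CCC=C(C)C)c1OC | intermediate
22 | dimethyl 2,3-bis{3-[(2E)-3,7-dimethylocta-2,6-dien-1-yl]-2,5-dimethoxyphenyl}butanedioate (meso plus racemic pair) | COC(=O)C(c1cc(OC)cc(C/C=C(\C)CCC=C(C)C)c1OC)C(C(=O)OC)c1cc(OC)cc(C/C=C(\C)CCC=C(C)C)c1OC | intermediate
23 | dimethyl (2R,3S)-2,3-bis{3-[(2E)-3,7-dimethylocta-2,6-dien-1-yl]-2,5-dimethoxyphenyl}butanedioate (meso) | COC(=O)[C@H](c1cc(OC)cc(C/C=C(\C)CCC=C(C)C)c1OC)[C@@H](C(=O)OC)c1cc(OC)cc(C/C=C(\C)CCC=C(C)C)c1OC | intermediate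
24 | dimethyl (2R,3S)-2,3-bis{5-[(2E)-3,7-dimethylocta-2,6-dien-1-yl]-3,6-dioxocyclohexa-1,4-dien-1-yl}butanedioate (meso), CNP0183145.1 | COC(=O)[C@H](C1=CC(=O)C=C(C/C=C(\C)CCC=C(C)C)C1=O)[C@@H](C(=O)OC)C1=CC(=O)C=C(C/C=C(\C)CCC=C(C)C)C1=O | target

Total step count: 9. Longest linear sequence: 8 steps (steps 1, 2, 4, 5, 6, 7, 8, 9); step 3 supplies 8 as a one-step side branch.

Steps most likely to fail

Step 5. The enolate addition to the hindered vinylogous ester carbonyl of 11 may stall through reversible (retro-aldol) addition and proton transfer, so that 11 is recovered or degraded on acid treatment. The fallback sets out from 11 and comes back to the route at 15. The two-carbon ester unit would be delivered as an alkoxyacetylide instead of an enolate. Lithium methoxyacetylide F1, generated from 2-chloro-1,1-dimethoxyethane and LiNEt2 in THF, should add irreversibly to 11 to give the methoxyethynyl carbinol F2. Dilute H2SO4 in wet THF would then hydrate the ynol ether to the hydroxy ester 14 and trigger the same 1,3-transposition to 15.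

Step 8. The displacement of the secondary benzylic iodide 21 by the equally hindered enolate 20 may be slow, so that 21 is consumed by elimination or by iodination of the electron-rich arene, and the coupling stalls. The fallback sets out from 19 (through its enolate 20) and comes back at the diastereomer mixture 22, which is equilibrated and crystallised to 23 as in step 8. The bond would be made reductively instead of oxidatively. Enolate 20 is brominated with CBr4 at −78 °C to the α-bromo ester F3. Atom-transfer radical coupling of F3 with Cu powder, CuBr and N,N,N′,N″,N″-pentamethyldiethylenetriamine in toluene should then dimerise the ester-stabilised benzylic radical to 22.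

Step 2. HBr liberated during the protonolysis may add to the trisubstituted alkenes, or the skipped enyne may isomerise under the Lewis-acidic boron reagent, eroding the yield of 5. The fallback sets out from 3 and comes back at vinyllithium 9 (and hence 11 in step 4). The vinyl anion equivalent would be made by hydrometalation instead of haloboration. Hydrostannation of 3 with Bu3SnH catalysed by Mo(CO)3(CNtBu)3 should place tin on the internal alkyne carbon to give the 2-stannyl triene F4. Tin–lithium exchange with MeLi in THF at −78 °C would then deliver 9 directly for addition to 8.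

Further compounds
F1 | step 5 | lithium methoxyacetylide | [Li]C#COC
F2 | step 5 | 4-[(4E)-5,9-dimethyldeca-1,4,8-trien-2-yl]-1-(methoxyethynyl)-4-methoxy-3-(propan-2-yloxy)cyclobut-2-en-1-ol (racemic diastereomers) | COC#CC1(O)C=C(OC(C)C)C1(OC)C(=C)C/C=C(\C)CCC=C(C)C
F3 | step 8 | methyl 2-bromo-2-{3-[(2E)-3,7-dimethylocta-2,6-dien-1-yl]-2,5-dimethoxyphenyl}acetate (racemic) | COC(=O)C(Br)c1cc(OC)cc(C/C=C(\C)CCC=C(C)C)c1OC
F4 | step 2 | tributyl[(4E)-5,9-dimethyldeca-1,4,8-trien-2-yl]stannane | C=C(C/C=C(\C)CCC=C(C)C)[Sn](CCCC)(CCCC)CCCC
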